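**Retrosynthetic overview**

1. Numbering: C7 bears the guaiacyl ring, C8 is the hydroxylated fusion carbon, C9 is OCH2; C7' bears the veratryl ring, C8' is the C–H fusion carbon, C9' is OCH2. Ring A = O–C7–C8–C8'–C9'; ring B = O–C7'–C8'–C8–C9.
2. Feature: the oxygenated fusion carbon C8 is bonded to benzylic C7, so C7=C8 can be written as a styrenyl silyl enol ether in which C8 accepts a C8' radical and C7 afterwards accepts the C9' oxygen.
3. Target ⇒ bis-silyl ether (fluoride) ⇒ epoxy silyl enol ether: C8–C8' by radical 5-exo closure (ring B first), then C7–O by polar closure (ring A second), in one flask with Cp2TiCl and then I2.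
4. Enol ether ⇒ alpha-alkoxy ketone ⇒ epoxy alcohol + diazoketone (Rh2(OAc)4 O–H insertion makes the C9–O bond); the diazoketone comes from homovanillic acid.
5. Epoxy alcohol ⇐ veratraldehyde by vinyl addition and Sharpless kinetic-resolution epoxidation; its carbinol centre (C7') is the only stereocentre carried through and directs C8', C8 and C7.

Key step: step 7

Assumption: veratraldehyde, vinylmagnesium bromide (THF solution) and homovanillic acid are purchased; the fallbacks take propargyl bromide, 4-iodo-2-methoxyphenol and methyl bromoacetate as commercial.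

**Route**

Step 1
Reactants: 1 veratraldehyde; 2 vinylmagnesium bromide
Product: 4 rac-1-(3,4-dimethoxyphenyl)prop-2-en-1-ol, via bromomagnesium alkoxide 3 (not isolated)
Conditions: vinylMgBr (1.2 equiv), THF, −20 → 0 °C; then aq NH4Cl
Reagents that add atoms: none
Why: Grignard 1,2-addition of the vinyl nucleophile to the aldehyde gives, after hydrolysis of alkoxide 3, the racemic allylic alcohol, which is resolved in step 2.

Step 2
Reactants: 4 rac-1-(3,4-dimethoxyphenyl)prop-2-en-1-ol
Product: 5 (R)-(3,4-dimethoxyphenyl)[(S)-oxiran-2-yl]methanol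
Conditions: Ti(OiPr)4 (0.10 equiv), D-(−)-diisopropyl tartrate (0.15 equiv), t-BuOOH (0.45 equiv, anhydrous), 4 Å MS, CH2Cl2, −20 °C
Reagents that add atoms: tert-butyl hydroperoxide, CC(C)(C)OO
Why: In this Sharpless kinetic resolution the D-(−)-tartrate titanium catalyst should epoxidise the (S)-enantiomer of 4 much faster than the (R)-enantiomer (which is left behind and separated) and on the face that gives the erythro epoxy alcohol, so the carbinol centre (later C7') is fixed by the choice of tartrate and the epoxide centre by reagent control; the carbinol descriptor becomes R only because the epoxide carbon now outranks the aryl carbon.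

Step 3
Reactants: 6 homovanillic acid
Product: 8 [4-(tert-butyldimethylsilyloxy)-3-methoxyphenyl]acetic acid, via bis-silylated silyl ester 7 (not isolated)
Conditions: TBSCl (2.3 equiv), imidazole (5 equiv), DMF, rt; then AcOH–THF–H2O (3:1:1), rt
Reagents that add atoms: tert-butyldimethylsilyl chloride, CC(C)(C)[Si](C)(C)Cl
Why: Imidazole-promoted silylation covers both the phenol and the acid, and the much more labile silyl ester is then hydrolysed selectively by aqueous acetic acid while the aryl silyl ether stays (protecting-group chemistry, no stereocentre).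

Step 4
Reactants: 8 [4-(tert-butyldimethylsilyloxy)-3-methoxyphenyl]acetic acid
Product: 10 1-diazo-3-[4-(tert-butyldimethylsilyloxy)-3-methoxyphenyl]propan-2-one, via mixed isobutyl carbonic anhydride 9 (not isolated)
Conditions: i-BuOCOCl (1.1 equiv), N-methylmorpholine (1.1 equiv), THF, −15 °C; then CH2N2 (3 equiv), Et2O, −15 → 0 °C
Reagents that add atoms: diazomethane, C=[N+]=[N-]
Why: Acylation of diazomethane by a mixed carbonic anhydride (first stage of the Arndt–Eistert sequence) gives the terminal diazoketone without mineral acid, which the aryl silyl ether tolerates.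

Step 5
Reactants: 5 (R)-(3,4-dimethoxyphenyl)[(S)-oxiran-2-yl]methanol; 10 1-diazo-3-[4-(tert-butyldimethylsilyloxy)-3-methoxyphenyl]propan-2-one
Product: 11 1-[4-(tert-butyldimethylsilyloxy)-3-methoxyphenyl]-3-{(R)-(3,4-dimethoxyphenyl)[(S)-oxiran-2-yl]methoxy}propan-2-one
Conditions: Rh2(OAc)4 (1 mol %), CH2Cl2 (0.3 M in 5), rt; 10 (1.3 equiv) added by syringe pump over 4 h
Reagents that add atoms: none
Why: Rhodium carbenoid O–H insertion (oxonium ylide, then 1,2-proton shift) joins the two halves under neutral conditions, so the epoxide is neither opened nor Payne-rearranged, and the C7' carbinol centre keeps its configuration because its C–O bond is not broken.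

Step 6
Reactants: 11 1-[4-(tert-butyldimethylsilyloxy)-3-methoxyphenyl]-3-{(R)-(3,4-dimethoxyphenyl)[(S)-oxiran-2-yl]methoxy}propan-2-one
Product: 12 (Z)-silyl enol ether ArCH=C(OTBS)CH2–O–CH(veratryl)(oxiranyl) with Ar = 4-(tert-butyldimethylsilyloxy)-3-methoxyphenyl
Conditions: TBSOTf (1.3 equiv), Et3N (2.5 equiv), CH2Cl2, −78 → 0 °C
Reagents that add atoms: tert-butyldimethylsilyl triflate, CC(C)(C)[Si](C)(C)OS(=O)(=O)C(F)(F)F
Why: Soft enolisation with a silyl triflate and an amine silylates the ketone on the side of the more acidic benzylic C7–H to give the aryl-conjugated enol ether, with the (Z) geometry (aryl cis to OSi) favoured by allylic strain; the geometry is not critical because C7 becomes planar in step 7.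

Step 7
Reactants: 12 (Z)-silyl enol ether ArCH=C(OTBS)CH2–O–CH(veratryl)(oxiranyl)
Product: 15 (7R,8S,7'S,8'R)-bis(tert-butyldimethylsilyl) ether of the target, via benzylic titanium alkoxide species 13 (not isolated), via benzylic iodide 14 (not isolated)
Conditions: Cp2TiCl2 (2.6 equiv), Zn dust, THF, rt, 1 h (green Cp2TiCl solution, decanted from Zn); added dropwise over 2 h to 12 in THF (0.02 M), 0 °C → rt; then I2 (1.5 equiv), THF, 0 °C → rt; aq Na2S2O3
Reagents that add atoms: none
Why: Proposed new method: Cp2TiCl (trivalent titanium) opens the epoxide by single-electron transfer to the secondary C8' radical carrying a C9' titanium alkoxide (the epoxide stereocentre is erased), this radical adds to C8 of the styrenyl silyl enol ether to close ring B by radical 5-exo-trig cyclisation, the resulting benzylic C7 radical is capped by a second Cp2TiCl (13), and iodine converts C7 into a benzylic iodide (14) whose ionisation lets the C9' alkoxide close ring A by polar 5-exo-tet substitution. The closest known reaction type is the Cp2TiCl/I2 epoxide-opening radical cyclisation of the same kind of epoxy ether onto plain cinnamyl ethers to give furofurans, with radical cyclisations onto beta-alkoxyacrylates as the analogy for attack at an oxygen-bearing alkene carbon; a 2-silyloxy-substituted cinnamyl acceptor has not been used and is the new element. C8' and C8 are set in a chair-like 5-exo transition state under control of C7': the veratryl group sits pseudo-equatorial, the CH2O[Ti] arm on C8' ends up trans to it and cis to the C7 arm on C8, so the later fusion is cis with OSi and H-8' on the convex face. C7 is set in the ionic closure, in which the aryl group should take the exo position next to the silyloxy oxygen and away from the ring B methylene on the concave face. The step needs 5-exo over 6-endo attack, which benzylic stabilisation of the C7 radical, the larger LUMO coefficient at C8 and the ether tether should secure, and cyclisation faster than capture of the beta-titanoxy radical (deoxygenation to the alkene), which slow addition of Cp2TiCl at high dilution should secure. It also needs 13 to keep its beta-silyloxy group until iodine arrives, for which the bulky, weakly Lewis-basic tert-butyldimethylsilyl ether and prompt addition of iodine at 0 °C are relied on.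

Step 8
Reactants: 15 (7R,8S,7'S,8'R)-bis(tert-butyldimethylsilyl) ether of the target
Product: 16 (7R,8S,7'S,8'R)-3,3',4'-trimethoxy-7,9':7',9-diepoxylignane-4,8-diol (target)
Conditions: TBAF (4 equiv), AcOH (4 equiv), THF, 0 °C → rt (40 °C if the tertiary ether is slow)
Reagents that add atoms: none
Why: Fluoride-mediated desilylation cleaves the aryl and the tertiary silyl ether, and the acetic acid buffer keeps the freed phenol protonated so that ring A is not opened through a quinone methide; no stereocentre is touched.

**Compound list**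

1 | veratraldehyde (3,4-dimethoxybenzaldehyde) | COc1ccc(C=O)cc1OC | starting material
2 | vinylmagnesium bromide | C=C[Mg]Br | starting material
3 | bromomagnesium 1-(3,4-dimethoxyphenyl)prop-2-en-1-olate (formed in the flask) | COc1ccc(C(O[Mg]Br)C=C)cc1OC | intermediate
4 | rac-1-(3,4-dimethoxyphenyl)prop-2-en-1-ol | COc1ccc(C(O)C=C)cc1OC | intermediate
5 | (R)-(3,4-dimethoxyphenyl)[(S)-oxiran-2-yl]methanol (erythro epoxy alcohol) | COc1ccc([C@@H](O)[C@@H]2CO2)cc1OC | intermediate
6 | homovanillic acid | COc1cc(CC(=O)O)ccc1O | starting material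
7 | tert-butyldimethylsilyl [4-(tert-butyldimethylsilyloxy)-3-methoxyphenyl]acetate (formed in the flask) | COc1cc(CC(=O)O[Si](C)(C)C(C)(C)C)ccc1O[Si](C)(C)C(C)(C)C | intermediate
8 | [4-(tert-butyldimethylsilyloxy)-3-methoxyphenyl]acetic acid | COc1cc(CC(=O)O)ccc1O[Si](C)(C)C(C)(C)C | intermediate
9 | mixed anhydride of 8 with isobutyl carbonic acid (formed in the flask) | COc1cc(CC(=O)OC(=O)OCC(C)C)ccc1O[Si](C)(C)C(C)(C)C | intermediate
10 | 1-diazo-3-[4-(tert-butyldimethylsilyloxy)-3-methoxyphenyl]propan-2-one | COc1cc(CC(=O)C=[N+]=[N-])ccc1O[Si](C)(C)C(C)(C)C | intermediate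
11 | 1-[4-(tert-butyldimethylsilyloxy)-3-methoxyphenyl]-3-{(R)-(3,4-dimethoxyphenyl)[(S)-oxiran-2-yl]methoxy}propan-2-one | COc1cc(CC(=O)CO[C@H](c2ccc(OC)c(OC)c2)[C@@H]3CO3)ccc1O[Si](C)(C)C(C)(C)C | intermediate
12 | (Z)-2-(tert-butyldimethylsilyloxy)-1-[4-(tert-butyldimethylsilyloxy)-3-methoxyphenyl]-3-{(R)-(3,4-dimethoxyphenyl)[(S)-oxiran-2-yl]methoxy}prop-1-ene (key-step precursor) | COc1cc(/C=C(O[Si](C)(C)C(C)(C)C)/CO[C@H](c2ccc(OC)c(OC)c2)[C@@H]3CO3)ccc1O[Si](C)(C)C(C)(C)C | intermediate
13 | ring B tetrahydrofuran (veratryl trans to CH2O[Ti], 8-OSi) with Cp2Ti(Cl)–O on C9' and Cp2Ti(Cl) on benzylic C7 (formed in the flask, C7 undefined) | COc1cc(C([Ti](Cl)(C4C=CC=C4)C5C=CC=C5)[C@@]2(O[Si](C)(C)C(C)(C)C)CO[C@H](c3ccc(OC)c(OC)c3)[C@H]2CO[Ti](Cl)(C4C=CC=C4)C5C=CC=C5)ccc1O[Si](C)(C)C(C)(C)C | intermediate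
14 | the same ring B tetrahydrofuran with iodine on benzylic C7 and Cp2Ti(Cl)–O on C9' (formed in the flask, C7 undefined) | COc1cc(C(I)[C@@]2(O[Si](C)(C)C(C)(C)C)CO[C@H](c3ccc(OC)c(OC)c3)[C@H]2CO[Ti](Cl)(C4C=CC=C4)C5C=CC=C5)ccc1O[Si](C)(C)C(C)(C)C | intermediate
15 | (7R,8S,7'S,8'R)-4,8-bis(tert-butyldimethylsilyloxy)-3,3',4'-trimethoxy-7,9':7',9-diepoxylignane (key-step product) | COc1cc([C@H]2OC[C@@H]3[C@@H](c4ccc(OC)c(OC)c4)OC[C@]23O[Si](C)(C)C(C)(C)C)ccc1O[Si](C)(C)C(C)(C)C | intermediate
16 | (7R,8S,7'S,8'R)-3,3',4'-trimethoxy-7,9':7',9-diepoxylignane-4,8-diol | COc1cc([C@H]2OC[C@@H]3[C@@H](c4ccc(OC)c(OC)c4)OC[C@]23O)ccc1O | target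

**Step count and risks**

Total steps: 8. Longest linear sequence: 6 steps (steps 1, 2, 5, 6, 7, 8 from veratraldehyde; equally steps 3, 4, 5, 6, 7, 8 from homovanillic acid).

Steps most likely to fail:

1. Step 7 (new method). Three processes may defeat it:
   - The attack on the fully substituted C8 may be too slow, so the C8' radical is captured by a second Cp2TiCl and the epoxide is simply deoxygenated.
   - The benzylic titanium species may lose its beta-silyloxy group before iodine is added.
   - The ionic closure may show poor facial selectivity at C7.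

   Fallback (known chemistry; sets out from 5, comes back at 16): O-propargylation of 5 (NaH, propargyl bromide, Bu4NI, THF, 0 °C) gives (R)-(3,4-dimethoxyphenyl)[(S)-oxiran-2-yl]methyl prop-2-ynyl ether F1. Sonogashira coupling with 4-iodo-2-methoxyphenol (Pd(PPh3)2Cl2, CuI, Et3N) gives the aryl alkyne F2. Cp2TiCl (trivalent titanium) opens the epoxide and the C8' radical closes 5-exo-dig onto the alkyne, a known epoxide–alkyne cyclisation class, to give the benzylidene tetrahydrofuran F3 with veratryl and CH2OH trans. OsO4/NMO dihydroxylation from the face away from the CH2OH arm gives the tetrol F4 with the C8 hydroxyl in place. Catalytic camphorsulfonic acid in CH2Cl2 then ionises the p-hydroxybenzylic C7–OH through the quinone methide and the C9' hydroxyl closes ring A to give 16.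

2. Step 5. The rhodium carbenoid may attack its own electron-rich ring (position para to OMe, giving an indanone) or dimerise faster than it inserts into the hindered secondary O–H. Fallback (sets out from 5 and 8, comes back at 11): Williamson alkylation of 5 (NaH, methyl bromoacetate, THF, 0 °C) gives methyl {(R)-(3,4-dimethoxyphenyl)[(S)-oxiran-2-yl]methoxy}acetate F5. The dianion of acid 8 (LiHMDS 2.2 equiv, THF, −78 °C) is acylated by F5 to the beta-keto acid F6, which loses CO2 on mild acidic work-up to give 11.

3. Step 8. The hindered tertiary silyl ether may be cleaved incompletely, and forcing conditions may epimerise C7 through quinone methide opening of ring A once the phenol is free. Fallback (sets out from 11, comes back at 16): TESOTf/Et3N at −78 °C gives the triethylsilyl enol ether F7. The cascade of step 7 then gives the triethylsilyl/tert-butyldimethylsilyl bis-ether F8, whose tertiary triethylsilyl ether and aryl silyl ether are both removed by buffered TBAF at 0 °C to give 16.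

**Further compounds**

F1 | step 7 | (R)-(3,4-dimethoxyphenyl)[(S)-oxiran-2-yl]methyl prop-2-ynyl ether | COc1ccc([C@@H](OCC#C)[C@@H]2CO2)cc1OC
F2 | step 7 | 4-(3-{(R)-(3,4-dimethoxyphenyl)[(S)-oxiran-2-yl]methoxy}prop-1-yn-1-yl)-2-methoxyphenol | COc1cc(C#CCO[C@H](c2ccc(OC)c(OC)c2)[C@@H]2CO2)ccc1O
F3 | step 7 | (7'S,8'R)-3,3',4'-trimethoxy-7',9-epoxylign-7-ene-4,9'-diol (alkene isomers) | COc1cc(C=C2CO[C@H](c3ccc(OC)c(OC)c3)[C@H]2CO)ccc1O
F4 | step 7 | (8S,7'S,8'R)-3,3',4'-trimethoxy-7',9-epoxylignane-4,7,8,9'-tetrol (C7 epimers) | COc1cc(C(O)[C@@]2(O)CO[C@H](c3ccc(OC)c(OC)c3)[C@H]2CO)ccc1O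
F5 | step 5 | methyl {(R)-(3,4-dimethoxyphenyl)[(S)-oxiran-2-yl]methoxy}acetate | COC(=O)CO[C@H](c1ccc(OC)c(OC)c1)[C@@H]1CO1
F6 | step 5 | 2-[4-(tert-butyldimethylsilyloxy)-3-methoxyphenyl]-4-{(R)-(3,4-dimethoxyphenyl)[(S)-oxiran-2-yl]methoxy}-3-oxobutanoic acid (not isolated, C2 epimers) | COc1cc(C(C(=O)O)C(=O)CO[C@H](c2ccc(OC)c(OC)c2)[C@@H]2CO2)ccc1O[Si](C)(C)C(C)(C)C
F7 | step 8 | (Z)-1-[4-(tert-butyldimethylsilyloxy)-3-methoxyphenyl]-3-{(R)-(3,4-dimethoxyphenyl)[(S)-oxiran-2-yl]methoxy}-2-(triethylsilyloxy)prop-1-ene | COc1cc(/C=C(O[Si](CC)(CC)CC)/CO[C@H](c2ccc(OC)c(OC)c2)[C@@H]3CO3)ccc1O[Si](C)(C)C(C)(C)C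
F8 | step 8 | (7R,8S,7'S,8'R)-4-(tert-butyldimethylsilyloxy)-3,3',4'-trimethoxy-8-(triethylsilyloxy)-7,9':7',9-diepoxylignane | COc1cc([C@H]2OC[C@@H]3[C@@H](c4ccc(OC)c(OC)c4)OC[C@]23O[Si](CC)(CC)CC)ccc1O[Si](C)(C)C(C)(C)C
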